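Slowness was what struck me in the earlier runs, and I wanted a number for it at each of the two visible steps.

| flask | Q | D | G | remark | time |
|---|---|---|---|---|---|
| Sunday's | 0.10 M | 0.21 M | 10 mM | run made earlier |  |
| Tuesday's | 0.10 M | 0.42 M | 10 mM | run made earlier |  |
| ash | 0.10 M | 0.150 M | 10 mM |  | 40 h |
| alder | 0.10 M | 0.300 M | 10 mM |  | 40 h |

| run | time / h | Z / % | Q / % | E / % |
|---|---|---|---|---|
| Sunday's | 1.50 | 11 | 88 | 0 |
| Sunday's | 4.00 | 20 | 71 | 0 |
| Sunday's | 8.00 | 29 | 53 | 10 |
| Sunday's | 12.0 | 31 | 36 | 17 |
| Sunday's | 15.0 | 30 | 29 | 22 |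
| Sunday's | 20.0 | 28 | 15 | 30 |
| Sunday's | 30.0 | 21 | 5 | 43 |
| Tuesday's | 1.50 | 10 | 90 | 0 |
| Tuesday's | 4.00 | 18 | 71 | 5 |
| Tuesday's | 8.00 | 20 | 50 | 17 |
| Tuesday's | 12.0 | 23 | 28 | 27 |
| Tuesday's | 15.0 | 20 | 22 | 32 |
| Tuesday's | 20.0 | 12 | 12 | 43 |
| Tuesday's | 30.0 | 5 | 7 | 53 |

(scatter of a reading: 1.5 percentage points)

* which of these there is most of at the end, counted by the Q in it, ash (E / Z / Q)
* which of these there is most of at the end, counted by the Q in it, alder (E / Z / Q)
* how much there is at the end of the one of these that leads, in percent of the Q charged: ash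
* how much there is at the end of the one of these that leads, in percent of the Q charged: alder

- a reading or a percentage of E counts all its forms, free or not
- a reading of Q is of its free form alone

Free Q decayed at about 0.102 h⁻¹ as a mean of the two runs, although Tuesday's run held 0.42 M of D against 0.21 M on Sunday's. E, on the other hand, grew per unit of Z at 0.0540 h⁻¹ on Sunday's run and 0.102 h⁻¹ on Tuesday's, so I scaled that pace with D.

My bench rule was the pseudo-first-order one: where there is more D than Q, take D as standing at its charge. That gave a fixed pace from Z to E of 0.0375 h⁻¹ in ash and 0.0751 h⁻¹ in alder. Running Q to Z to E on these paces gave 33.1% for ash and 12.6% for alder. This is the Z share, the part of Z and E together that stands as Z at the end. Each lay below 0.5, so I expected E to lead Z.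

The last readings lacked 33.0% of the Q on average. Keeping that gap, I reckoned E at 43.7% in ash and 57.1% in alder.

The border of the rule lies in the ratio of charges. If each E takes one D, a full yield spends 66.7% of ash's D and 33.3% of alder's, and my E spends 29.1% and 19.0%. So I expected the real Z share in ash to stand somewhat above mine.

The forecast named E for ash at 43% and E for alder at 57%, from the same readings as mine, and said of D: “D appears little depleted, and any depletion would trim k only modestly”.

The flask gave E in ash at 45.9%, with Z at 24.4%, and E in alder at 59.3%, with Z at 7.74%.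

    Q + G → G + Z (k = 7.20 M⁻¹ h⁻¹)
    G + Z ⇌ X (K = 9.00 M⁻¹, k = 82.0 M⁻¹ h⁻¹)
    D + X → G + E (k = 4.70 M⁻¹ h⁻¹)
    Q + E ⇌ L, settled at all times (K = 230 M⁻¹)

The Z share in ash came to 34.7% against my 33.1%, with D at 69.4% of its charge, and in alder to 11.5% against my 12.6%. The neighbour flask was alder with G cut to 0.0040 M. Running both paces at 0.400 of their alder values, I got a Z share of 49.6% and free Q of 19.5%. That flask ended with free Q at 21%, a Z share of 44.5%, and E at 29.9%.

(The earlier runs and the new flask come from a simulation for an exercise; scatter was added.)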